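## Retrosynthetic overview (disconnections listed in the order the bonds are made)

1. From 7-bromoindole 1 and allene 2 (through chloroindole 3 and allylborane 4, both made in the flask): C2–C(tert-prenyl) bond by reverse prenylation (→ 5), then C7–CH2 bond by linear-selective coupling with prenylboronate 6 (→ indole fragment 7).
2. Quinone–indole C–C bonds: two successive addition–eliminations on bromanil 8, first the hindered 7 (→ 9), then indole 10 para to it (→ 11).
3. Key disconnection, made last: both C(sp2)–OCH3 bonds of target 14, from dibromide 11 and methanol (through 12 and 13) by amine-catalysed double substitution. The bromides first steer the two C–C couplings and then become the methoxy groups.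
4. Rings: none is built. Both indole rings and the six-membered ring are bought, and the quinone oxidation level of 8 is kept to the end (no redox steps, no protecting groups).

Assumption: the target SMILES holds no stereocentre and no stereogenic double bond, so the compound is treated as achiral; rotational isomerism about the hindered indole–quinone bond is not specified and is not controlled.

## Route

Step 1
Reactants: 1 7-bromo-1H-indole; 2 3-methylbuta-1,2-diene
Product: 5 7-bromo-2-(2-methylbut-3-en-2-yl)-1H-indole, via 7-bromo-3-chloro-1H-indole 3 (not isolated), via B-prenyl-9-BBN 4 (not isolated)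
Conditions: t-BuOCl, Et3N, THF, −78 °C; then 4 (2 equiv, from 9-BBN and 2, THF, rt), −78 °C → rt; aq NaHCO3
Reagents that add atoms: none
Why: Reverse prenylation of a 3-chloroindole by allylboration, in which the allylborane adds to the C=N bond of the 3H-indole tautomer through a six-membered transition state so that the tertiary carbon of the prenyl unit ends on C2, and Et3N-assisted loss of HCl restores the indole; no prenyl alkene is yet present, so the hypochlorite is chemoselective, and no stereocentre is formed.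

Step 2
Reactants: 5 7-bromo-2-(2-methylbut-3-en-2-yl)-1H-indole; 6 4,4,5,5-tetramethyl-2-(3-methylbut-2-en-1-yl)-1,3,2-dioxaborolane (prenylboronic acid pinacol ester)
Product: 7 2-(2-methylbut-3-en-2-yl)-7-(3-methylbut-2-en-1-yl)-1H-indole
Conditions: 6 (1.5 equiv), PdCl2(IPent)(3-chloropyridine) (2 mol %; IPent = 1,3-bis[2,6-di(pentan-3-yl)phenyl]imidazol-2-ylidene), 5 M aq KOH, THF, 70 °C
Reagents that add atoms: none
Why: Suzuki–Miyaura allyl–aryl coupling in which the bulky carbene ligand makes reductive elimination occur from the less hindered primary σ-prenyl palladium species, so the linear prenyl arene forms, while the free N–H and the neopentyl-type terminal alkene of 5 are tolerated.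

Step 3
Reactants: 7 2-(2-methylbut-3-en-2-yl)-7-(3-methylbut-2-en-1-yl)-1H-indole; 8 bromanil (2,3,5,6-tetrabromocyclohexa-2,5-diene-1,4-dione)
Product: 9 2,3,5-tribromo-6-[2-(2-methylbut-3-en-2-yl)-7-(3-methylbut-2-en-1-yl)-1H-indol-3-yl]cyclohexa-2,5-diene-1,4-dione
Conditions: 8 (1.3 equiv), Cs2CO3, MeCN, 0 °C → rt
Reagents that add atoms: none
Why: Nucleophilic vinylic substitution (addition–elimination) of indole C3 on the vinylogous acyl bromide 8, with the hindered indole used first against the most electrophilic quinone; the indolyl group then deactivates the product as a vinylogous amide, so substitution stops after one bromide.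

Step 4
Reactants: 9 2,3,5-tribromo-6-[2-(2-methylbut-3-en-2-yl)-7-(3-methylbut-2-en-1-yl)-1H-indol-3-yl]cyclohexa-2,5-diene-1,4-dione; 10 1H-indole
Product: 11 2,5-dibromo-3-(1H-indol-3-yl)-6-[2-(2-methylbut-3-en-2-yl)-7-(3-methylbut-2-en-1-yl)-1H-indol-3-yl]cyclohexa-2,5-diene-1,4-dione
Conditions: 10 (1.2 equiv), Cs2CO3, MeCN, rt
Reagents that add atoms: none
Why: Second addition–elimination, in which the donor indolyl group of 9 deactivates the carbonyl it is conjugated to and the neighbouring C–Br, so indole attacks the bromide-bearing carbon β to the other carbonyl (para to the first indolyl) and leaves the two bromides exactly where the methoxy groups belong.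

Step 5
Reactants: 11 2,5-dibromo-3-(1H-indol-3-yl)-6-[2-(2-methylbut-3-en-2-yl)-7-(3-methylbut-2-en-1-yl)-1H-indol-3-yl]cyclohexa-2,5-diene-1,4-dione
Product: 14 2-(1H-indol-3-yl)-3,6-dimethoxy-5-[2-(2-methylbut-3-en-2-yl)-7-(3-methylbut-2-en-1-yl)-1H-indol-3-yl]cyclohexa-2,5-diene-1,4-dione, via monomethoxy bromoquinone 12 (not isolated), via isomeric monomethoxy bromoquinone 13 (not isolated)
Conditions: DABCO (3 equiv), dry MeOH–THF (1:1), 4 Å MS, 45 °C
Reagents that add atoms: methanol (SMILES: CO)
Why: Proposed new method: nucleophilic-amine catalysis of a double alkoxy-dehalogenation on a donor-deactivated haloquinone, in which neutral DABCO (which the quinone cannot dehydrogenate to an enamine) adds to each bromide-bearing carbon of the undeprotonated substrate and expels bromide to give a quinonyl-ammonium (a vinylogous acyl ammonium), methanol then attacks the same, now strongly activated carbon and DABCO leaves, so both C–OCH3 bonds form without the methoxide that would deprotonate the indole N–H groups, switch off the electrophile and over-add to ketals; the closest known reaction types are DABCO-catalysed SNAr alkoxylation of chloro-azines, DMAP-type acyl transfer and the classical alkoxide substitution of haloquinones.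

## Compound list

1 | 7-bromo-1H-indole | Brc1cccc2cc[nH]c12 | starting material
2 | 3-methylbuta-1,2-diene | CC(C)=C=C | starting material
3 | 7-bromo-3-chloro-1H-indole | Clc1c[nH]c2c(Br)cccc12 | intermediate (not isolated)
4 | B-prenyl-9-BBN, 9-(3-methylbut-2-en-1-yl)-9-borabicyclo[3.3.1]nonane | CC(C)=CCB1C2CCCC1CCC2 | intermediate (not isolated)
5 | 7-bromo-2-(2-methylbut-3-en-2-yl)-1H-indole | C=CC(C)(C)c1cc2cccc(Br)c2[nH]1 | intermediate
6 | 4,4,5,5-tetramethyl-2-(3-methylbut-2-en-1-yl)-1,3,2-dioxaborolane | CC(C)=CCB1OC(C)(C)C(C)(C)O1 | starting material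
7 | 2-(2-methylbut-3-en-2-yl)-7-(3-methylbut-2-en-1-yl)-1H-indole | C=CC(C)(C)c1cc2cccc(CC=C(C)C)c2[nH]1 | intermediate
8 | bromanil, 2,3,5,6-tetrabromocyclohexa-2,5-diene-1,4-dione | O=C1C(Br)=C(Br)C(=O)C(Br)=C1Br | starting material
9 | 2,3,5-tribromo-6-[2-(2-methylbut-3-en-2-yl)-7-(3-methylbut-2-en-1-yl)-1H-indol-3-yl]cyclohexa-2,5-diene-1,4-dione | C=CC(C)(C)c1[nH]c2c(CC=C(C)C)cccc2c1C1=C(Br)C(=O)C(Br)=C(Br)C1=O | intermediate
10 | 1H-indole | c1ccc2[nH]ccc2c1 | starting material
11 | 2,5-dibromo-3-(1H-indol-3-yl)-6-[2-(2-methylbut-3-en-2-yl)-7-(3-methylbut-2-en-1-yl)-1H-indol-3-yl]cyclohexa-2,5-diene-1,4-dione | C=CC(C)(C)c1[nH]c2c(CC=C(C)C)cccc2c1C1=C(Br)C(=O)C(c2c[nH]c3ccccc23)=C(Br)C1=O | intermediate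
12 | 2-bromo-6-(1H-indol-3-yl)-5-methoxy-3-[2-(2-methylbut-3-en-2-yl)-7-(3-methylbut-2-en-1-yl)-1H-indol-3-yl]cyclohexa-2,5-diene-1,4-dione (methoxy next to the unsubstituted indolyl) | C=CC(C)(C)c1[nH]c2c(CC=C(C)C)cccc2c1C1=C(Br)C(=O)C(c2c[nH]c3ccccc23)=C(OC)C1=O | intermediate (not isolated)
13 | 2-bromo-3-(1H-indol-3-yl)-5-methoxy-6-[2-(2-methylbut-3-en-2-yl)-7-(3-methylbut-2-en-1-yl)-1H-indol-3-yl]cyclohexa-2,5-diene-1,4-dione (methoxy next to the diprenylated indolyl) | C=CC(C)(C)c1[nH]c2c(CC=C(C)C)cccc2c1C1=C(OC)C(=O)C(c2c[nH]c3ccccc23)=C(Br)C1=O | intermediate (not isolated)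
14 | 2-(1H-indol-3-yl)-3,6-dimethoxy-5-[2-(2-methylbut-3-en-2-yl)-7-(3-methylbut-2-en-1-yl)-1H-indol-3-yl]cyclohexa-2,5-diene-1,4-dione | C=CC(C)(C)c1[nH]c2c(CC=C(C)C)cccc2c1C1=C(OC)C(=O)C(c2c[nH]c3ccccc23)=C(OC)C1=O | target

## Step count and risks

Total step count: 5. Longest linear sequence: 5 steps (1 → 5 → 7 → 9 → 11 → 14).

Three steps most likely to fail:

**Step 5 (the proposed new step).** DABCO may not add to the donor-deactivated, hindered C–Br carbons, or the ammonium intermediate may be hydrolysed by traces of water. The fallback uses known chemistry and sets out from 11. NaOH in aqueous MeOH at reflux hydrolyses both vinylogous acyl bromides to 2,5-dihydroxy-3-(1H-indol-3-yl)-6-[2-(2-methylbut-3-en-2-yl)-7-(3-methylbut-2-en-1-yl)-1H-indol-3-yl]cyclohexa-2,5-diene-1,4-dione F5. Its two acidic enolic OH groups are then O-methylated with Me3SiCHN2 in MeOH–toluene at 0 °C, which leaves the indole N–H groups untouched. This forms the C–O bonds by O-alkylation and not by substitution at the ring carbon, and it comes back to the route at 14.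

**Step 1.** The 3-chloroindole 3 is labile, tert-butanol consumes part of the allylborane, and the 7-bromo group crowds the nitrogen that must bind boron. The fallback sets out from 1 and avoids halogenation altogether. Reductive allylboration with triprenylborane, B(CH2CH=CMe2)3, in THF at rt to 60 °C, followed by NaOH/MeOH work-up, gives racemic 7-bromo-2-(2-methylbut-3-en-2-yl)indoline F1. Dehydrogenation with MnO2 in CH2Cl2 removes its only stereocentre, and the sequence comes back to the route at 5.

**Step 3.** The 2-tert-alkyl indole is a hindered nucleophile, and bromanil can be over-substituted or hydrolysed by the base. The fallback sets out from 7 and replaces base-mediated substitution by acid-promoted conjugate addition and oxidation. Compound 7 and commercial 2,5-dibromo-1,4-benzoquinone (AcOH or catalytic H2SO4 in THF, rt) give the hydroquinone 2,5-dibromo-3-[2-(2-methylbut-3-en-2-yl)-7-(3-methylbut-2-en-1-yl)-1H-indol-3-yl]benzene-1,4-diol F2. DDQ oxidises it to 2,5-dibromo-3-[2-(2-methylbut-3-en-2-yl)-7-(3-methylbut-2-en-1-yl)-1H-indol-3-yl]cyclohexa-2,5-diene-1,4-dione F3. Conjugate addition of indole 10 in AcOH gives 2,5-dibromo-3-(1H-indol-3-yl)-6-[2-(2-methylbut-3-en-2-yl)-7-(3-methylbut-2-en-1-yl)-1H-indol-3-yl]benzene-1,4-diol F4. A second DDQ oxidation comes back to the route at 11, so steps 3 and 4 are both replaced.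

## Further compounds

F1 | step 1 | 7-bromo-2-(2-methylbut-3-en-2-yl)indoline (racemic) | C=CC(C)(C)C1Cc2cccc(Br)c2N1
F2 | step 3 | 2,5-dibromo-3-[2-(2-methylbut-3-en-2-yl)-7-(3-methylbut-2-en-1-yl)-1H-indol-3-yl]benzene-1,4-diol | C=CC(C)(C)c1[nH]c2c(CC=C(C)C)cccc2c1-c1c(Br)c(O)cc(Br)c1O
F3 | step 3 | 2,5-dibromo-3-[2-(2-methylbut-3-en-2-yl)-7-(3-methylbut-2-en-1-yl)-1H-indol-3-yl]cyclohexa-2,5-diene-1,4-dione | C=CC(C)(C)c1[nH]c2c(CC=C(C)C)cccc2c1C1=C(Br)C(=O)C=C(Br)C1=O
F4 | step 3 | 2,5-dibromo-3-(1H-indol-3-yl)-6-[2-(2-methylbut-3-en-2-yl)-7-(3-methylbut-2-en-1-yl)-1H-indol-3-yl]benzene-1,4-diol | C=CC(C)(C)c1[nH]c2c(CC=C(C)C)cccc2c1-c1c(Br)c(O)c(-c2c[nH]c3ccccc23)c(Br)c1O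
F5 | step 5 | 2,5-dihydroxy-3-(1H-indol-3-yl)-6-[2-(2-methylbut-3-en-2-yl)-7-(3-methylbut-2-en-1-yl)-1H-indol-3-yl]cyclohexa-2,5-diene-1,4-dione | C=CC(C)(C)c1[nH]c2c(CC=C(C)C)cccc2c1C1=C(O)C(=O)C(c2c[nH]c3ccccc23)=C(O)C1=O
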